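Start from time: target ages in the vessel, so work with the fraction of it left and not with the amount made.

all flasks: substrate 1.4 M
- noon: time 3.0 d; a closed flask charged with all of it at once and left for 3.0 d
- dusk: one stirred flow tank at steady state, fed with the mixture as stated, mean residence time 3.0 d

    substrate ⇌ target + by-product (K1 = 0.35 M, k1 = 0.0068 h⁻¹)
    target → over-reaction product (k2 = 0.0077 h⁻¹)

* the set-up with the highest share of target in all that became target or over-reaction product, at the outlet or at the end ("none" if the first two lie within 2 percentage points) (noon / dusk / none)
* share of target in all that became target or over-reaction product, at the outlet or at the end, noon
* share of target in all that became target or over-reaction product, at the outlet or at the end, dusk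

- the stated concentrations are those of everything mixed, before any reaction; amounts are the same in each set-up
- run time (noon): 3.0 d

Each asked share, the selectivity for target, is a fraction left: target still there over all that became target. Take the loss number, the over-reaction constant times the time, 0.554. In dusk at steady state, the target made equals the target leaving by flow plus the target lost, and the residence time equals the run time, so the fraction left is 64.3%. In noon, suppose target is made steadily; the fraction left is then 76.8%, and noon leads.

The weak link is that steady making: the net rate of the first step shrinks both with falling c(substrate) and with the growing way back, c(target)·c(by-product). Reforge it: let the net rate fall evenly to 0.333 of its starting value, a third. Making then centres at 0.417 of the run, so the mean age of target at the end, the time since the average target was made, is 1.75 d. The fraction left becomes 72.4%. Check the guess: by-product reaches 0.457 M, and the net rate at the end, over its starting value, comes back as 0.365, close to the guess. Commit to 72.4% for noon.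

The forecast names noon, with 73% for noon and 64.3% for dusk, a little above my noon figure: “The flask keeps target young and low for much of the run”.

The simulation gives 73.2% for noon and 64.3% for dusk, so noon leads. In noon, the first step had half of its turnover behind it by 1.13 d, the over-reaction step by 1.95 d. At 1.13 d in noon, target was made 4.49 times faster than used up, each step taken net, and at 3.00 d still 1.35 times, with 67.5% substrate present. Carry the same share of the run to noon read at 5.0 d: the mean age is 2.92 d, and the fraction left 58.3%. That reading gives 57.2%, below dusk's 64.3%.

All constants were chosen freely; what happens was integrated by code.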